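**Plan**

1. Numbering is that of the 8,9-seco-ent-kaurane skeleton: ring A = C1–C5 and C10; ten-membered ring = C5–C6–C7–C8=C14–C13–C12–C11–C9–C10; cyclopentenone = C8, C14, C13, C16, C15.
2. Enabling feature: the C5–C10 bond is shared by ring A and the ten-membered ring; C10 is quaternary and α to the C9 ketone, so C1=C10(CH3)–C9=O is a 2-methyl enone dienophile and C2–C3–C4–C5 a diene whose terminus C5 is tied to C10 through C6–C7–C8=C14–C13–C12–C11–C9.
3. Retrosynthesis: C16=C17 from a C17 silyl ether; the second C4 methyl from hydromethylation of a C3=C4 alkene; then C1–C2 and C5–C10 together by an intramolecular Diels–Alder reaction, which opens ring A and the ten-membered ring at once; then C7–C8 (Ni/Cr coupling), C9–C10, C12–C13 and C16–C17.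
4. Forward: (R)-4-silyloxycyclopentenone becomes a cyclopentenone carrying the dienophile arm, the diene arm is joined at C8, one [4+2] forms ring A and the ten-membered ring, and hydromethylation and unmasking of the exocyclic methylene finish.
5. Stereochemistry: C13 from the chiral-pool enone (anti conjugate addition, the directing centre is then eliminated); C7 from a ligand-controlled Ni/Cr coupling; C5 and C10 from the Diels–Alder step (E diene, ketone-exo transition state gives the trans relation; the face is set by C7 and C13).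

Key step: step 13

Assumption: the (S)-oxazoline–sulfonamide ligand of step 11 is taken to give the C7 R carbinol; if the opposite sense is found, its enantiomer is used.

**Route**

Step 1
Reactants: 1 (R)-4-[(tert-butyldimethylsilyl)oxy]cyclopent-2-en-1-one; 2 2-(2-bromoethyl)-1,3-dioxolane
Product: 5 (2S,3R,4R)-4-[(tert-butyldimethylsilyl)oxy]-3-[2-(1,3-dioxolan-2-yl)ethyl]-2-(hydroxymethyl)cyclopentan-1-one, via Grignard reagent 3 (not isolated), via magnesium enolate 4 (not isolated)
Conditions: 2, Mg, THF; CuBr·SMe2 (10 mol%), 1, THF, −78 °C; then CH2O gas (cracked paraformaldehyde), −78 °C; aq. NH4Cl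
Reagents that add atoms: formaldehyde, C=O
Why: Copper-catalysed 1,4-addition of the Grignard reagent should occur anti to the C4 silyloxy group (setting the future C13), and the regiodefined magnesium enolate is trapped by monomeric formaldehyde trans to the new chain (conjugate addition–aldol three-component coupling), which places C17 on the future C16 without a separate enolisation.

Step 2
Reactants: 5 (2S,3R,4R)-4-[(tert-butyldimethylsilyl)oxy]-3-[2-(1,3-dioxolan-2-yl)ethyl]-2-(hydroxymethyl)cyclopentan-1-one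
Product: 7 (4S,5S)-5-{[(tert-butyldiphenylsilyl)oxy]methyl}-4-[2-(1,3-dioxolan-2-yl)ethyl]cyclopent-2-en-1-one, via bis-silyl ether 6 (not isolated)
Conditions: TBDPSCl, imidazole, CH2Cl2, 0 °C; then DBU (1.1 equiv), 0 °C
Reagents that add atoms: tert-butyl(chloro)diphenylsilane, CC(C)(C)[Si](Cl)(c1ccccc1)c1ccccc1
Why: Silylation masks the primary alcohol (the future exocyclic methylene), and DBU then removes the ring silyloxy group by E1cB elimination through the unhindered C5 methylene enolate to give the conjugated enone, erasing the centre that only served to direct step 1; the tertiary α-hydrogen next to the CH2OSi group is less acidic and should survive at 0 °C.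

Step 3
Reactants: 7 (4S,5S)-5-{[(tert-butyldiphenylsilyl)oxy]methyl}-4-[2-(1,3-dioxolan-2-yl)ethyl]cyclopent-2-en-1-one
Product: 8 (4S,5S)-5-{[(tert-butyldiphenylsilyl)oxy]methyl}-4-(3-oxopropyl)cyclopent-2-en-1-one
Conditions: pyridinium p-toluenesulfonate (cat.), acetone/H2O, 55 °C
Reagents that add atoms: water, O
Why: Mild acid-catalysed acetal hydrolysis should free the aldehyde while the enone, the silyl ether and the β-silyloxy ketone array tolerate the weak acid.

Step 4
Reactants: 8 (4S,5S)-5-{[(tert-butyldiphenylsilyl)oxy]methyl}-4-(3-oxopropyl)cyclopent-2-en-1-one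
Product: 9 (4S,5S)-5-{[(tert-butyldiphenylsilyl)oxy]methyl}-4-(3-hydroxy-4-methylpent-4-en-1-yl)cyclopent-2-en-1-one (both carbinol epimers)
Conditions: 2-bromopropene, CrCl2 (4 equiv), NiCl2 (2 mol%), DMF, rt
Reagents that add atoms: 2-bromopropene, C=C(C)Br
Why: Nozaki–Hiyama–Kishi coupling (oxidative addition of the C–Br bond to zerovalent nickel, transmetalation to chromium) should add the isopropenyl group to the aldehyde only, the enone being inert to the alkenylchromium reagent; both C9 epimers form, which does not matter because C9 becomes a ketone in step 6.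

Step 5
Reactants: 9 (4S,5S)-5-{[(tert-butyldiphenylsilyl)oxy]methyl}-4-(3-hydroxy-4-methylpent-4-en-1-yl)cyclopent-2-en-1-one
Product: 10 (4R,5S)-5-{[(tert-butyldiphenylsilyl)oxy]methyl}-4-(3-hydroxy-4-methylpent-4-en-1-yl)-2-iodocyclopent-2-en-1-one (both carbinol epimers)
Conditions: I2, pyridine/CH2Cl2, 0 °C to rt
Reagents that add atoms: iodine, II
Why: α-Iodination of the enone by reversible conjugate addition of pyridine, iodination of the enolate and loss of pyridine; only the cyclopentenone has a vinylic α-hydrogen, and the step precedes the oxidation so that the isopropenyl ketone, which could also take up pyridine and iodine, is not yet present.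

Step 6
Reactants: 10 (4R,5S)-5-{[(tert-butyldiphenylsilyl)oxy]methyl}-4-(3-hydroxy-4-methylpent-4-en-1-yl)-2-iodocyclopent-2-en-1-one
Product: 11 (4R,5S)-5-{[(tert-butyldiphenylsilyl)oxy]methyl}-2-iodo-4-(4-methyl-3-oxopent-4-en-1-yl)cyclopent-2-en-1-one
Conditions: Dess–Martin periodinane, pyridine, CH2Cl2, 0 °C
Reagents that add atoms: none
Why: Dess–Martin oxidation of the allylic alcohol should give the 2-methyl enone (the dienophile) under non-basic conditions that spare the vinyl iodide and the β-silyloxy ketone.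

Step 7
Reactants: 12 3-[(tert-butyldimethylsilyl)oxy]propanal
Product: 13 (2E)-5-[(tert-butyldimethylsilyl)oxy]-2-methylpent-2-enal
Conditions: Ph3P=C(CH3)CHO, toluene, 80 °C
Reagents that add atoms: 2-(triphenylphosphoranylidene)propanal, CC(C=O)=P(c1ccccc1)(c1ccccc1)c1ccccc1
Why: Wittig reaction with the stabilised, non-basic formyl ylide should give the (E)-trisubstituted enal without β-elimination of the silyloxy group.

Step 8
Reactants: 13 (2E)-5-[(tert-butyldimethylsilyl)oxy]-2-methylpent-2-enal
Product: 14 tert-butyldimethyl{[(3E)-4-methylhexa-3,5-dien-1-yl]oxy}silane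
Conditions: Ph3PCH3Br, KOtBu, THF, 0 °C
Reagents that add atoms: methyltriphenylphosphonium bromide, C[P+](c1ccccc1)(c1ccccc1)c1ccccc1.[Br-]
Why: Wittig methylenation of the enal carbonyl builds the terminal vinyl group of the diene and leaves the E trisubstituted alkene unchanged.

Step 9
Reactants: 14 tert-butyldimethyl{[(3E)-4-methylhexa-3,5-dien-1-yl]oxy}silane
Product: 15 (3E)-4-methylhexa-3,5-dien-1-ol
Conditions: TBAF, THF, 0 °C
Reagents that add atoms: none
Why: Fluoride cleaves the primary silyl ether; nothing else in the molecule is sensitive.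

Step 10
Reactants: 15 (3E)-4-methylhexa-3,5-dien-1-ol
Product: 16 (3E)-4-methylhexa-3,5-dienal
Conditions: Dess–Martin periodinane, pyridine, CH2Cl2, 0 °C; used crude at once
Reagents that add atoms: none
Why: Buffered Dess–Martin oxidation should give the β,γ-unsaturated aldehyde without migration of the diene into conjugation, provided it is used immediately.

Step 11
Reactants: 11 (4R,5S)-5-{[(tert-butyldiphenylsilyl)oxy]methyl}-2-iodo-4-(4-methyl-3-oxopent-4-en-1-yl)cyclopent-2-en-1-one; 16 (3E)-4-methylhexa-3,5-dienal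
Product: 17 (4S,5S)-5-{[(tert-butyldiphenylsilyl)oxy]methyl}-2-[(1R,3E)-1-hydroxy-4-methylhexa-3,5-dien-1-yl]-4-(4-methyl-3-oxopent-4-en-1-yl)cyclopent-2-en-1-one
Conditions: CrCl2 (3 equiv), (S)-N-[2-(4-isopropyl-4,5-dihydro-1,3-oxazol-2-yl)-6-methylphenyl]methanesulfonamide (3.3 equiv), Et3N, THF; NiCl2 (cat.), rt
Reagents that add atoms: none
Why: Asymmetric Nozaki–Hiyama–Kishi coupling: oxidative addition of the C–I bond to zerovalent nickel, transmetalation to chromium and addition of the ligand-bound alkenylchromium species to the aldehyde should form C7–C8, with the chiral sulfonamide ligand choosing the aldehyde face (reagent control, C7 R) because the resident centres are too remote to interfere; the non-basic reagent leaves the β,γ-unsaturated aldehyde and both enones untouched.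

Step 12
Reactants: 17 (4S,5S)-5-{[(tert-butyldiphenylsilyl)oxy]methyl}-2-[(1R,3E)-1-hydroxy-4-methylhexa-3,5-dien-1-yl]-4-(4-methyl-3-oxopent-4-en-1-yl)cyclopent-2-en-1-one
Product: 18 (4S,5S)-2-[(1R,3E)-1-acetoxy-4-methylhexa-3,5-dien-1-yl]-5-{[(tert-butyldiphenylsilyl)oxy]methyl}-4-(4-methyl-3-oxopent-4-en-1-yl)cyclopent-2-en-1-one
Conditions: Ac2O, pyridine, CH2Cl2, 0 °C to rt (no DMAP)
Reagents that add atoms: acetic anhydride, CC(=O)OC(C)=O
Why: O-Acetylation installs the C7 acetate of the target with retention (only the O–H bond reacts); a nucleophilic catalyst is left out to avoid SN2′ isomerisation of this Morita–Baylis–Hillman-type acetate.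

Step 13
Reactants: 18 (4S,5S)-2-[(1R,3E)-1-acetoxy-4-methylhexa-3,5-dien-1-yl]-5-{[(tert-butyldiphenylsilyl)oxy]methyl}-4-(4-methyl-3-oxopent-4-en-1-yl)cyclopent-2-en-1-one
Product: 19 (5R,7R,10R,13S,16S)-7-acetoxy-17-[(tert-butyldiphenylsilyl)oxy]-19-nor-8,9-secokaura-3,8(14)-diene-9,15-dione (ent-kaurane numbering; ring A cyclohexene trans-fused to the ten-membered ring)
Conditions: toluene (2 mM), 2,6-di-tert-butyl-4-methylphenol (cat.), 130 °C, sealed vessel
Reagents that add atoms: none
Why: A thermal, concerted, suprafacial [4+2] cycloaddition between the C1=C10 2-methyl enone (activated by the C9 ketone) and the C2=C3–C4(CH3)=C5 diene should form C1–C2 and C5–C10 in one step, the tether enforcing the C5-to-C10 orientation, which is also the "ortho" orientation favoured by the C5 alkyl group. The closest known reaction type is the macrocycle-forming intramolecular Diels–Alder reaction, in which a cyclohexene and a carbocycle of about eleven to fourteen members are closed together. Ring A closes as the six-membered ring of the cycloaddition itself, and the ten-membered ring closes through the same C5–C10 bond in the fused (type 1) mode, the eight-atom tether C6–C7–C8=C14–C13–C12–C11–C9 being stiffened by the cyclopentenone atoms C8, C14, C13 and the sp2 C9. The relative configuration of C5 and C10 follows from the E diene (C6 outside) and the transition state with the tether carbonyl exo and the C10 methyl endo, the usual preference of 2-methyl enones, which puts C9 and C6 trans (H-5 anti to the C20 methyl). The absolute sense at C5 and C10 should be set by the tether: C13 fixes the cyclopentenone face from which the C12 arm leaves and so the helicity of the forming E-cyclodecene, and of the two exo transition states only the one leading to 5R,10R keeps the C7 acetoxy group pseudo-equatorial on a chair-like C5–C6–C7–C8···C9–C10 fold like rings B and C of the parent kaurane. The step needs site selectivity (the ring enone C8=C14 cannot reach the diene through its two-atom link), exo and π-facial selectivity as described, and suppression of intermolecular cycloaddition, which high dilution and the radical inhibitor should secure.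

Step 14
Reactants: 19 (5R,7R,10R,13S,16S)-7-acetoxy-17-[(tert-butyldiphenylsilyl)oxy]-19-nor-8,9-secokaura-3,8(14)-diene-9,15-dione
Product: 21 (5R,7R,10R,13S,16S)-7-acetoxy-17-[(tert-butyldiphenylsilyl)oxy]-8,9-secokaur-8(14)-ene-9,15-dione, via sulfonyl hydrazide 20 (not isolated)
Conditions: Fe(acac)3 (30 mol%), PhSiH3, CH2=NNHSO2CH3, THF/MeOH, rt; then MeOH, 60 °C
Reagents that add atoms: N′-methylidenemethanesulfonohydrazide, C=NNS(C)(=O)=O
Why: Markovnikov hydromethylation by metal-hydride hydrogen atom transfer: the iron hydride delivers H to C3, the tertiary C4 radical adds to the formaldehyde hydrazone, and the sulfonyl hydrazide loses methanesulfinic acid and N2 on warming in methanol, so C4 becomes a non-stereogenic gem-dimethyl carbon; C3=C4 is the only electron-rich alkene, the enone C8=C14 being a poor acceptor for hydrogen atom transfer.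

Step 15
Reactants: 21 (5R,7R,10R,13S,16S)-7-acetoxy-17-[(tert-butyldiphenylsilyl)oxy]-8,9-secokaur-8(14)-ene-9,15-dione
Product: 22 (5R,7R,10R,13S,16S)-7-acetoxy-17-hydroxy-8,9-secokaur-8(14)-ene-9,15-dione
Conditions: HF·pyridine, THF/pyridine, 0 °C to rt
Reagents that add atoms: none
Why: Buffered HF should remove the silyl group from the primary oxygen without touching the acetate or causing retro-aldol cleavage of the β-hydroxy ketone.

Step 16
Reactants: 22 (5R,7R,10R,13S,16S)-7-acetoxy-17-hydroxy-8,9-secokaur-8(14)-ene-9,15-dione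
Product: 24 (5R,7R,10R,13S)-7-acetoxy-8,9-secokaura-8(14),16-diene-9,15-dione (target CNP0421845.1), via mesylate 23 (not isolated)
Conditions: MsCl, Et3N (excess), CH2Cl2, 0 °C to rt
Reagents that add atoms: none
Why: Mesylation of the primary alcohol followed by E1cB elimination through the C15 enolate (β-elimination of a β-sulfonyloxy ketone) should unveil the C16=C17 exocyclic methylene and remove the temporary C16 centre, giving the target.

**Compound list**

1 | (R)-4-[(tert-butyldimethylsilyl)oxy]cyclopent-2-en-1-one | O=C1C=C[C@H](O[Si](C)(C)C(C)(C)C)C1 | starting material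
2 | 2-(2-bromoethyl)-1,3-dioxolane | BrCCC1OCCO1 | starting material
3 | [2-(1,3-dioxolan-2-yl)ethyl]magnesium bromide | Br[Mg]CCC1OCCO1 | intermediate (not isolated)
4 | bromomagnesium enolate of (3R,4R)-4-[(tert-butyldimethylsilyl)oxy]-3-[2-(1,3-dioxolan-2-yl)ethyl]cyclopentanone | Br[Mg]OC1=C[C@@H](CCC2OCCO2)[C@H](O[Si](C)(C)C(C)(C)C)C1 | intermediate (not isolated)
5 | (2S,3R,4R)-4-[(tert-butyldimethylsilyl)oxy]-3-[2-(1,3-dioxolan-2-yl)ethyl]-2-(hydroxymethyl)cyclopentan-1-one | O=C1C[C@@H](O[Si](C)(C)C(C)(C)C)[C@H](CCC2OCCO2)[C@H]1CO | intermediate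
6 | (2S,3R,4R)-4-[(tert-butyldimethylsilyl)oxy]-2-{[(tert-butyldiphenylsilyl)oxy]methyl}-3-[2-(1,3-dioxolan-2-yl)ethyl]cyclopentan-1-one | O=C1C[C@@H](O[Si](C)(C)C(C)(C)C)[C@H](CCC2OCCO2)[C@H]1CO[Si](c3ccccc3)(c3ccccc3)C(C)(C)C | intermediate (not isolated)
7 | (4S,5S)-5-{[(tert-butyldiphenylsilyl)oxy]methyl}-4-[2-(1,3-dioxolan-2-yl)ethyl]cyclopent-2-en-1-one | O=C1C=C[C@H](CCC2OCCO2)[C@H]1CO[Si](c3ccccc3)(c3ccccc3)C(C)(C)C | intermediate
8 | (4S,5S)-5-{[(tert-butyldiphenylsilyl)oxy]methyl}-4-(3-oxopropyl)cyclopent-2-en-1-one | O=C1C=C[C@H](CCC=O)[C@H]1CO[Si](c2ccccc2)(c2ccccc2)C(C)(C)C | intermediate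
9 | (4S,5S)-5-{[(tert-butyldiphenylsilyl)oxy]methyl}-4-(3-hydroxy-4-methylpent-4-en-1-yl)cyclopent-2-en-1-one (carbinol epimers) | O=C1C=C[C@H](CCC(O)C(C)=C)[C@H]1CO[Si](c2ccccc2)(c2ccccc2)C(C)(C)C | intermediate
10 | (4R,5S)-5-{[(tert-butyldiphenylsilyl)oxy]methyl}-4-(3-hydroxy-4-methylpent-4-en-1-yl)-2-iodocyclopent-2-en-1-one (carbinol epimers) | O=C1C(I)=C[C@H](CCC(O)C(C)=C)[C@H]1CO[Si](c2ccccc2)(c2ccccc2)C(C)(C)C | intermediate
11 | (4R,5S)-5-{[(tert-butyldiphenylsilyl)oxy]methyl}-2-iodo-4-(4-methyl-3-oxopent-4-en-1-yl)cyclopent-2-en-1-one | O=C1C(I)=C[C@H](CCC(=O)C(C)=C)[C@H]1CO[Si](c2ccccc2)(c2ccccc2)C(C)(C)C | intermediate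
12 | 3-[(tert-butyldimethylsilyl)oxy]propanal | O=CCCO[Si](C)(C)C(C)(C)C | starting material
13 | (2E)-5-[(tert-butyldimethylsilyl)oxy]-2-methylpent-2-enal | O=C/C(C)=C/CCO[Si](C)(C)C(C)(C)C | intermediate
14 | tert-butyldimethyl{[(3E)-4-methylhexa-3,5-dien-1-yl]oxy}silane | C=C/C(C)=C/CCO[Si](C)(C)C(C)(C)C | intermediate
15 | (3E)-4-methylhexa-3,5-dien-1-ol | C=C/C(C)=C/CCO | intermediate
16 | (3E)-4-methylhexa-3,5-dienal | C=C/C(C)=C/CC=O | intermediate
17 | (4S,5S)-5-{[(tert-butyldiphenylsilyl)oxy]methyl}-2-[(1R,3E)-1-hydroxy-4-methylhexa-3,5-dien-1-yl]-4-(4-methyl-3-oxopent-4-en-1-yl)cyclopent-2-en-1-one | O=C1C([C@H](O)C/C=C(C)/C=C)=C[C@H](CCC(=O)C(C)=C)[C@H]1CO[Si](c2ccccc2)(c2ccccc2)C(C)(C)C | intermediate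
18 | (4S,5S)-2-[(1R,3E)-1-acetoxy-4-methylhexa-3,5-dien-1-yl]-5-{[(tert-butyldiphenylsilyl)oxy]methyl}-4-(4-methyl-3-oxopent-4-en-1-yl)cyclopent-2-en-1-one | O=C1C([C@H](OC(C)=O)C/C=C(C)/C=C)=C[C@H](CCC(=O)C(C)=C)[C@H]1CO[Si](c2ccccc2)(c2ccccc2)C(C)(C)C | intermediate
19 | (5R,7R,10R,13S,16S)-7-acetoxy-17-[(tert-butyldiphenylsilyl)oxy]-19-nor-8,9-secokaura-3,8(14)-diene-9,15-dione | O=C1C2=C[C@H](CCC(=O)[C@]3(C)CCC=C(C)[C@H]3C[C@H]2OC(C)=O)[C@H]1CO[Si](c4ccccc4)(c4ccccc4)C(C)(C)C | intermediate
20 | N′-methanesulfonyl hydrazinomethyl adduct at C4 of 19 (C4 epimers) | O=C1C2=C[C@H](CCC(=O)[C@]3(C)CCCC(C)(CNNS(C)(=O)=O)[C@H]3C[C@H]2OC(C)=O)[C@H]1CO[Si](c4ccccc4)(c4ccccc4)C(C)(C)C | intermediate (not isolated)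
21 | (5R,7R,10R,13S,16S)-7-acetoxy-17-[(tert-butyldiphenylsilyl)oxy]-8,9-secokaur-8(14)-ene-9,15-dione | O=C1C2=C[C@H](CCC(=O)[C@]3(C)CCCC(C)(C)[C@H]3C[C@H]2OC(C)=O)[C@H]1CO[Si](c4ccccc4)(c4ccccc4)C(C)(C)C | intermediate
22 | (5R,7R,10R,13S,16S)-7-acetoxy-17-hydroxy-8,9-secokaur-8(14)-ene-9,15-dione | O=C1C2=C[C@H](CCC(=O)[C@]3(C)CCCC(C)(C)[C@H]3C[C@H]2OC(C)=O)[C@H]1CO | intermediate
23 | 17-O-methanesulfonate of 22 | O=C1C2=C[C@H](CCC(=O)[C@]3(C)CCCC(C)(C)[C@H]3C[C@H]2OC(C)=O)[C@H]1COS(C)(=O)=O | intermediate (not isolated)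
24 | (5R,7R,10R,13S)-7-acetoxy-8,9-secokaura-8(14),16-diene-9,15-dione (ent-kaurane series) | C=C1C(=O)C2=C[C@@H]1CCC(=O)[C@]1(C)CCCC(C)(C)[C@H]1C[C@H]2OC(C)=O | target

**Step count**

Total: 16 steps. Longest linear sequence: 12 steps (steps 1–6 and 11–16); steps 7–10 make the diene aldehyde 16.

**Steps most likely to fail**

Step 13 (Diels–Alder closure of ring A and the ten-membered ring). The medium ring may close too slowly, so that intermolecular cycloaddition or a thermal 1,3-shift of the allylic acetate takes over, or the two exo transition states may not be told apart (poor π-facial selectivity). Fallback: the two rings are closed separately, ring A by a catalyst-controlled intermolecular Diels–Alder reaction and the ten-membered ring by an intramolecular Ni/Cr coupling. It sets out from 9, which Dess–Martin periodinane oxidises to the dienone (4S,5S)-5-{[(tert-butyldiphenylsilyl)oxy]methyl}-4-(4-methyl-3-oxopent-4-en-1-yl)cyclopent-2-en-1-one F1. The terminal isopropenyl ketone of F1, a far better dienophile than the ring enone, is combined with diene 14 under a chiral oxazaborolidinium Lewis acid, 1-(2-methylphenyl)-3,3-diphenyltetrahydro-1H,3H-pyrrolo[1,2-c][1,3,2]oxazaborole activated by HNTf2, in CH2Cl2 at −78 to −20 °C, with the catalyst antipode chosen for the 5R,10R face; this gives the exo cyclohexene adduct F2. I2/pyridine converts F2 into the 2-iodo enone F3. Pyridinium p-toluenesulfonate in MeOH removes only the primary tert-butyldimethylsilyl group to give the primary alcohol F4, and Dess–Martin periodinane gives the aldehyde F5. CrCl2/NiCl2 (cat.) in DMSO/THF at high dilution, with the ligand of step 11, closes the ten-membered ring at C7–C8 to the macrocyclic allylic alcohol F6. Ac2O/pyridine then gives 19, where the route is rejoined.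

Step 14 (hydromethylation). Hydrogen atom transfer to the enone, or transannular capture of the C4 radical by C14 of the enone, may compete with trapping by the hydrazone. Fallback: a polar sequence from 19. Markovnikov addition of HCl (gas, CH2Cl2, −78 °C) to C3=C4 gives the tertiary chloride F7 (4-chloro-19-nor derivative of 21), used crude. AlMe3 in CH2Cl2 at −78 °C then transfers a methyl group to the tertiary carbon within the ion pair, faster than it adds to the ketones, and gives 21.

Step 11 (ligand-controlled Ni/Cr coupling). The chiral ligand may give poor facial selectivity at C7, or a ligand-free background reaction may erode it. Fallback: the coupling of 11 and 16 is run without chiral ligand (CrCl2, NiCl2 cat., DMSO) and the C7 epimers are separated by chromatography. The 1′S epimer of 17, F8, is inverted by Mitsunobu esterification with acetic acid (PPh3, diisopropyl azodicarboxylate, THF), which gives acetate 18 directly; the 1′R epimer 17 is acetylated as in step 12.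

Further compounds
F1 | step 13 | (4S,5S)-5-{[(tert-butyldiphenylsilyl)oxy]methyl}-4-(4-methyl-3-oxopent-4-en-1-yl)cyclopent-2-en-1-one | O=C1C=C[C@H](CCC(=O)C(C)=C)[C@H]1CO[Si](c2ccccc2)(c2ccccc2)C(C)(C)C
F2 | step 13 | (4S,5S)-4-{3-[(1R,2R)-2-{2-[(tert-butyldimethylsilyl)oxy]ethyl}-1,3-dimethylcyclohex-3-en-1-yl]-3-oxopropyl}-5-{[(tert-butyldiphenylsilyl)oxy]methyl}cyclopent-2-en-1-one | O=C1C=C[C@H](CCC(=O)[C@]2(C)CCC=C(C)[C@H]2CCO[Si](C)(C)C(C)(C)C)[C@H]1CO[Si](c3ccccc3)(c3ccccc3)C(C)(C)C
F3 | step 13 | 2-iodo derivative of F2 | O=C1C(I)=C[C@H](CCC(=O)[C@]2(C)CCC=C(C)[C@H]2CCO[Si](C)(C)C(C)(C)C)[C@H]1CO[Si](c3ccccc3)(c3ccccc3)C(C)(C)C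
F4 | step 13 | primary alcohol from F3 (2-hydroxyethyl side chain on the cyclohexene) | O=C1C(I)=C[C@H](CCC(=O)[C@]2(C)CCC=C(C)[C@H]2CCO)[C@H]1CO[Si](c3ccccc3)(c3ccccc3)C(C)(C)C
F5 | step 13 | aldehyde from F4 (2-oxoethyl side chain on the cyclohexene) | O=C1C(I)=C[C@H](CCC(=O)[C@]2(C)CCC=C(C)[C@H]2CC=O)[C@H]1CO[Si](c3ccccc3)(c3ccccc3)C(C)(C)C
F6 | step 13 | (5R,7R,10R,13S,16S)-17-[(tert-butyldiphenylsilyl)oxy]-7-hydroxy-19-nor-8,9-secokaura-3,8(14)-diene-9,15-dione | O=C1C2=C[C@H](CCC(=O)[C@]3(C)CCC=C(C)[C@H]3C[C@H]2O)[C@H]1CO[Si](c4ccccc4)(c4ccccc4)C(C)(C)C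
F7 | step 14 | 4-chloro-19-nor derivative of 21 (tertiary chloride at C4) | O=C1C2=C[C@H](CCC(=O)[C@]3(C)CCCC(C)(Cl)[C@H]3C[C@H]2OC(C)=O)[C@H]1CO[Si](c4ccccc4)(c4ccccc4)C(C)(C)C
F8 | step 11 | (4S,5S)-5-{[(tert-butyldiphenylsilyl)oxy]methyl}-2-[(1S,3E)-1-hydroxy-4-methylhexa-3,5-dien-1-yl]-4-(4-methyl-3-oxopent-4-en-1-yl)cyclopent-2-en-1-one | O=C1C([C@@H](O)C/C=C(C)/C=C)=C[C@H](CCC(=O)C(C)=C)[C@H]1CO[Si](c2ccccc2)(c2ccccc2)C(C)(C)C
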